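**Plan**
- Retrosynthesis: the 5-O-tosyl and 4'-O-benzyl groups come off last; ring C is then cut at three bonds at once, O1–C8a, C4–C4a and O1–C2.
- This leaves a ring A aryne and an arylpropiolic acid that carries O1, C2, C3, C4 and ring B.
- Enabling feature: C8a (bearing O1) and C4a (bearing C4) are adjacent carbons of ring A, with the 8-methoxy group on one flank and the 5-oxygen on the other. Ring A can therefore serve as a C4a≡C8a aryne whose 5-oxygen, held as a sulfonate, steers the addition.
- Forward: the silyl triflate of ring A is made in five steps from 3-hydroxy-4,5-dimethoxybenzaldehyde and the acid in four steps from 2,3,4-trihydroxybenzaldehyde.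
- Rings A and B are bought in; ring C is the only ring formed (step 10), followed by detosylation and hydrogenolysis.
- Stereochemistry: the target has no stereocentre and no configurable double bond, so nothing has to be set.

Key step: step 10

Remark: flavone numbering (O1, C2 to C8a, primed positions in ring B) is used for ring A positions of intermediates; in 11 the triflate, not the tosylate, is assumed to be the group expelled on desilylation.

**Route**

Step 1
Reactants: 1 3-hydroxy-4,5-dimethoxybenzaldehyde
Product: 2 5-formyl-2,3-dimethoxyphenyl N-isopropylcarbamate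
Conditions: i-PrNCO, Et3N (cat.), CH2Cl2, rt
Reagents that add atoms: isopropyl isocyanate, CC(C)N=C=O
Why: Amine-catalysed addition of the phenol to the isocyanate (carbamoylation) should install the N-monoalkyl carbamate that later directs lithiation and can be removed under mild amine conditions, while the aldehyde is left alone.

Step 2
Reactants: 2 5-formyl-2,3-dimethoxyphenyl N-isopropylcarbamate
Product: 4 5-hydroxy-2,3-dimethoxyphenyl N-isopropylcarbamate, via aryl formate 3 (not isolated)
Conditions: mCPBA, CH2Cl2, 0 °C to rt; then MeOH, HCl (cat.), rt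
Reagents that add atoms: 3-chloroperoxybenzoic acid (mCPBA), O=C(OO)c1cccc(Cl)c1
Why: In this Baeyer–Villiger (Dakin-type) oxidation the para-methoxy group should make the aryl group migrate as it does for 3,4,5-trimethoxybenzaldehyde, and acid-catalysed transesterification of the labile aryl formate should free the phenol without touching the acid-stable carbamate.

Step 3
Reactants: 4 5-hydroxy-2,3-dimethoxyphenyl N-isopropylcarbamate
Product: 8 3-hydroxy-5,6-dimethoxy-2-(trimethylsilyl)phenyl N-isopropylcarbamate, via N,O-bis(trimethylsilyl) derivative 5 (not isolated), via aryllithium 6 (not isolated), via tris(trimethylsilyl) compound 7 (not isolated)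
Conditions: TMSOTf (2.2 equiv), TMEDA, Et2O, 0 °C to rt; n-BuLi (3.3 equiv), TMEDA, −78 °C; TMSCl, −78 °C to rt; aq. NaHCO3/MeOH work-up
Reagents that add atoms: chlorotrimethylsilane, C[Si](C)(C)Cl
Why: This is a directed ortho-metalation of an O-aryl carbamate silylated in the flask on N and on the phenol (Hoppe–Snieckus protocol), in which the only free position ortho to the carbamate is the carbon between the two ring oxygens, so lithiation and TMSCl quench should place silicon there (an O-to-C silyl shift from the neighbouring silyl ether would give the same product) and the N- and O-silyl groups fall off on mild aqueous methanolysis.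

Step 4
Reactants: 8 3-hydroxy-5,6-dimethoxy-2-(trimethylsilyl)phenyl N-isopropylcarbamate
Product: 9 3-[(isopropylcarbamoyl)oxy]-4,5-dimethoxy-2-(trimethylsilyl)phenyl 4-methylbenzenesulfonate
Conditions: TsCl, Et3N, DMAP (cat.), CH2Cl2, 0 °C to rt
Reagents that add atoms: 4-toluenesulfonyl chloride, Cc1ccc(cc1)S(=O)(=O)Cl
Why: DMAP-catalysed sulfonylation of the free phenol should proceed because Et3N is too weak a base to trigger E1cB loss of the N–H carbamate, and the basic, non-acidic medium avoids protodesilylation of the electron-rich arylsilane.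

Step 5
Reactants: 9 3-[(isopropylcarbamoyl)oxy]-4,5-dimethoxy-2-(trimethylsilyl)phenyl 4-methylbenzenesulfonate
Product: 11 5,6-dimethoxy-3-(tosyloxy)-2-(trimethylsilyl)phenyl trifluoromethanesulfonate, via silylphenol 10 (not isolated)
Conditions: DBU, Et2NH, MeCN, 40 °C; then PhNTf2, rt
Reagents that add atoms: N-phenylbis(trifluoromethanesulfonimide), O=S(=O)(N(c1ccccc1)S(=O)(=O)C(F)(F)F)C(F)(F)F
Why: E1cB cleavage of the N-monoalkyl carbamate by DBU, with the isocyanate trapped by Et2NH, should free the hindered silylphenoxide, which is triflated in the same flask (the one-pot carbamate-to-triflate conversion used for silylaryl triflates), the aryl tosylate being inert to the amine at this temperature.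

Step 6
Reactants: 12 2,3,4-trihydroxybenzaldehyde
Product: 13 4-(benzyloxy)-2,3-dihydroxybenzaldehyde
Conditions: BnBr (1.0 equiv), NaHCO3, KI (cat.), DMF, 40 °C
Reagents that add atoms: benzyl bromide, BrCc1ccccc1
Why: In this Williamson etherification the weak base should ionise only the most acidic 4-hydroxyl (para to the formyl group, not chelated to it), the selectivity known for gallacetophenone and 2,4-dihydroxybenzaldehyde.

Step 7
Reactants: 13 4-(benzyloxy)-2,3-dihydroxybenzaldehyde
Product: 14 4-(benzyloxy)-2,3-dimethoxybenzaldehyde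
Conditions: MeI, K2CO3, DMF, rt
Reagents that add atoms: iodomethane, CI
Why: Exhaustive Williamson O-methylation in DMF should alkylate both remaining phenols, including the chelated 2-hydroxyl, and leaves the benzyl ether in place.

Step 8
Reactants: 14 4-(benzyloxy)-2,3-dimethoxybenzaldehyde
Product: 15 1-(benzyloxy)-4-(2,2-dibromovinyl)-2,3-dimethoxybenzene
Conditions: CBr4, PPh3, CH2Cl2, 0 °C
Reagents that add atoms: tetrabromomethane, BrC(Br)(Br)Br
Why: The Corey–Fuchs (Ramirez) dibromo-olefination is reliable for electron-rich aromatic aldehydes and adds the one carbon that becomes C3.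

Step 9
Reactants: 15 1-(benzyloxy)-4-(2,2-dibromovinyl)-2,3-dimethoxybenzene
Product: 17 3-[4-(benzyloxy)-2,3-dimethoxyphenyl]prop-2-ynoic acid, via lithium acetylide 16 (not isolated)
Conditions: n-BuLi (2.2 equiv), THF, −78 °C; CO2, −78 °C to rt; aq. HCl
Reagents that add atoms: carbon dioxide, O=C=O
Why: In the second stage of the Corey–Fuchs sequence bromine–lithium exchange, Fritsch–Buttenberg–Wiechell rearrangement and deprotonation should give the lithium acetylide, whose carboxylation with CO2 delivers the propiolic acid directly, the benzyl and methyl ethers being stable to n-BuLi at −78 °C.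

Step 10
Reactants: 11 5,6-dimethoxy-3-(tosyloxy)-2-(trimethylsilyl)phenyl trifluoromethanesulfonate (1.5 equiv) and 17 3-[4-(benzyloxy)-2,3-dimethoxyphenyl]prop-2-ynoic acid
Product: 20 4'-benzyloxy-7,8,2',3'-tetramethoxy-5-(tosyloxy)flavone, via aryne 18 (not isolated), via hydroxyaryl ynone 19 (not isolated)
Conditions: CsF (4 equiv), THF, sealed tube, 125 °C
Reagents that add atoms: none
Why: Fluoride attacks silicon of 11 and the neighbouring triflate, a far better nucleofuge than the tosylate on the other side, leaves to give the C4a≡C8a aryne 18; the carboxylate of 17 adds through oxygen at C8a, the C4a anion attacks the adjacent ester carbonyl through a four-membered intermediate, and its opening shifts the acyl group to C4a (C4–C4a) to give the phenoxide of ynone 19. The closest known reaction is the addition of carboxylic acids to arynes with O-to-C acyl shift (insertion of the aryne into the C–O bond of the acid), which is documented to run on to flavones when the acid is an arylpropiolic acid. Ring C then closes by 6-endo-dig oxa-Michael addition of the C8a phenoxide to the ynone (O1–C2) and protonation at C3 gives 20; no stereocentre is formed. The selectivity needed is oxygen at C8a and not at C4a: the 5-tosyloxy group is a stronger sigma acceptor than the 8-methoxy group and is the bulkier flank, so the developing aryl anion should sit at C4a next to the sulfonate and attack should go to the distal carbon C8a, the sense in which 3-sulfonyloxy arynes are known to react. Because O1 arrives with the acid and the 5-oxygen stays masked, ring closure has only one phenoxide to use, so the 6,7-dimethoxy isomer cannot arise from closure onto the other ring A oxygen. A tosylate rather than a triflate is chosen at C5 so that the C4a anion should acylate faster than it expels the sulfonate.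

Step 11
Reactants: 20 4'-benzyloxy-7,8,2',3'-tetramethoxy-5-(tosyloxy)flavone
Product: 21 4'-benzyloxy-5-hydroxy-7,8,2',3'-tetramethoxyflavone
Conditions: K2CO3, MeOH, 50 °C
Reagents that add atoms: none
Why: Sulfonate methanolysis by attack of methoxide at sulfur should be easy here because the 5-oxide of the electron-poor chromone ring is a good leaving group, as in the mild-base removal of tosyl groups from flavones, and the benzyl and methyl ethers are untouched.

Step 12
Reactants: 21 4'-benzyloxy-5-hydroxy-7,8,2',3'-tetramethoxyflavone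
Product: 22 5,4'-dihydroxy-7,8,2',3'-tetramethoxyflavone
Conditions: H2 (1 atm), 10% Pd/C, EtOAc/MeOH, rt
Reagents that add atoms: none
Why: Hydrogenolysis of the benzyl ether over Pd/C should free the 4'-phenol, the chromone double bond and the aryl methyl ethers being stable at 1 atm and rt.

**Compound list**
1 | 3-hydroxy-4,5-dimethoxybenzaldehyde | COc1cc(C=O)cc(O)c1OC | starting material
2 | 5-formyl-2,3-dimethoxyphenyl N-isopropylcarbamate | COc1cc(C=O)cc(OC(=O)NC(C)C)c1OC | intermediate
3 | 3-[(isopropylcarbamoyl)oxy]-4,5-dimethoxyphenyl formate | COc1cc(OC=O)cc(OC(=O)NC(C)C)c1OC | intermediate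
4 | 5-hydroxy-2,3-dimethoxyphenyl N-isopropylcarbamate | COc1cc(O)cc(OC(=O)NC(C)C)c1OC | intermediate
5 | 2,3-dimethoxy-5-[(trimethylsilyl)oxy]phenyl N-isopropyl-N-(trimethylsilyl)carbamate | COc1cc(O[Si](C)(C)C)cc(OC(=O)N(C(C)C)[Si](C)(C)C)c1OC | intermediate
6 | [2-{[isopropyl(trimethylsilyl)carbamoyl]oxy}-3,4-dimethoxy-6-[(trimethylsilyl)oxy]phenyl]lithium | COc1cc(O[Si](C)(C)C)c([Li])c(OC(=O)N(C(C)C)[Si](C)(C)C)c1OC | intermediate
7 | 5,6-dimethoxy-2-(trimethylsilyl)-3-[(trimethylsilyl)oxy]phenyl N-isopropyl-N-(trimethylsilyl)carbamate | COc1cc(O[Si](C)(C)C)c([Si](C)(C)C)c(OC(=O)N(C(C)C)[Si](C)(C)C)c1OC | intermediate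
8 | 3-hydroxy-5,6-dimethoxy-2-(trimethylsilyl)phenyl N-isopropylcarbamate | COc1cc(O)c([Si](C)(C)C)c(OC(=O)NC(C)C)c1OC | intermediate
9 | 3-[(isopropylcarbamoyl)oxy]-4,5-dimethoxy-2-(trimethylsilyl)phenyl 4-methylbenzenesulfonate | COc1cc(OS(=O)(=O)c2ccc(C)cc2)c([Si](C)(C)C)c(OC(=O)NC(C)C)c1OC | intermediate
10 | 3-hydroxy-4,5-dimethoxy-2-(trimethylsilyl)phenyl 4-methylbenzenesulfonate | COc1cc(OS(=O)(=O)c2ccc(C)cc2)c([Si](C)(C)C)c(O)c1OC | intermediate
11 | 5,6-dimethoxy-3-(tosyloxy)-2-(trimethylsilyl)phenyl trifluoromethanesulfonate | COc1cc(OS(=O)(=O)c2ccc(C)cc2)c([Si](C)(C)C)c(OS(=O)(=O)C(F)(F)F)c1OC | intermediate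
12 | 2,3,4-trihydroxybenzaldehyde | O=Cc1ccc(O)c(O)c1O | starting material
13 | 4-(benzyloxy)-2,3-dihydroxybenzaldehyde | O=Cc1ccc(OCc2ccccc2)c(O)c1O | intermediate
14 | 4-(benzyloxy)-2,3-dimethoxybenzaldehyde | COc1c(C=O)ccc(OCc2ccccc2)c1OC | intermediate
15 | 1-(benzyloxy)-4-(2,2-dibromovinyl)-2,3-dimethoxybenzene | COc1c(C=C(Br)Br)ccc(OCc2ccccc2)c1OC | intermediate
16 | {[4-(benzyloxy)-2,3-dimethoxyphenyl]ethynyl}lithium | [Li]C#Cc1ccc(OCc2ccccc2)c(OC)c1OC | intermediate
17 | 3-[4-(benzyloxy)-2,3-dimethoxyphenyl]prop-2-ynoic acid | O=C(O)C#Cc1ccc(OCc2ccccc2)c(OC)c1OC | intermediate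
18 | 5,6-dimethoxy-3-(tosyloxy)-1,2-didehydrobenzene (aryne, triple bond C4a≡C8a) | COC1=C(OC)C#CC(OS(=O)(=O)c2ccc(C)cc2)=C1 | intermediate
19 | 3-[4-(benzyloxy)-2,3-dimethoxyphenyl]-1-[2-hydroxy-3,4-dimethoxy-6-(tosyloxy)phenyl]prop-2-yn-1-one | COc1cc(OS(=O)(=O)c2ccc(C)cc2)c(C(=O)C#Cc2ccc(OCc3ccccc3)c(OC)c2OC)c(O)c1OC | intermediate
20 | 4'-benzyloxy-7,8,2',3'-tetramethoxy-5-(tosyloxy)flavone | COc1cc(OS(=O)(=O)c2ccc(C)cc2)c2c(=O)cc(-c3ccc(OCc4ccccc4)c(OC)c3OC)oc2c1OC | intermediate
21 | 4'-benzyloxy-5-hydroxy-7,8,2',3'-tetramethoxyflavone | COc1cc(O)c2c(=O)cc(-c3ccc(OCc4ccccc4)c(OC)c3OC)oc2c1OC | intermediate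
22 | 5,4'-dihydroxy-7,8,2',3'-tetramethoxyflavone | COc1cc(O)c2c(=O)cc(-c3ccc(O)c(OC)c3OC)oc2c1OC | target

**Totals**
Total step count: 12 (steps 1–5 for the aryne precursor, steps 6–9 for the acid, steps 10–12 for union and deprotection).
Longest linear sequence: 8 steps (1 → 22 through steps 1–5 and 10–12).

**Steps most likely to fail**

Step 10. Three processes could spoil it:
- The carboxylate may add at C4a instead of C8a, since the 8-methoxy group pulls the opposite way to the 5-sulfonate.
- The C4a anion may expel the tosylate (a second aryne) or simply be protonated to the aryl ester before the acyl shift.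
- The acid may decarboxylate at the temperature the acyl shift needs.

The fallback fixes the regiochemistry by a carbonylative route that reuses the silicon handle. It sets out from 9 and 15 and comes back at 20. ICl in CH2Cl2 should replace silicon by iodine at the ipso carbon of 9 to give 2-iodo-3-[(isopropylcarbamoyl)oxy]-4,5-dimethoxyphenyl 4-methylbenzenesulfonate F1. DBU/Et2NH then removes the carbamate to give 3-hydroxy-2-iodo-4,5-dimethoxyphenyl 4-methylbenzenesulfonate F2. Dibromoalkene 15 with n-BuLi, through acetylide 16 and a water quench, gives 1-(benzyloxy)-4-ethynyl-2,3-dimethoxybenzene F3. Carbonylative Sonogashira coupling of F2 with F3 (PdCl2(PPh3)2, CO at 1 atm, Et2NH) should give ynone 19, whose only free phenol closes ring C to 20.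

Step 3. Three processes could spoil it:
- Incomplete silylation in the flask may leave an N–H or O–H that consumes base or lets the carbamate collapse to the isocyanate.
- The carbamoyl group may undergo an anionic Fries shift on warming.
- The very electron-rich arylsilane may undergo protodesilylation on work-up.

The fallback replaces the transient protection by an isolated, base-stable silyl ether and forms the C–Si bond on that compound. It sets out from 4 and comes back at 8. TBSCl/imidazole gives 5-[(tert-butyldimethylsilyl)oxy]-2,3-dimethoxyphenyl N-isopropylcarbamate F4. TMSOTf/TMEDA then gives its N-silyl derivative 5-[(tert-butyldimethylsilyl)oxy]-2,3-dimethoxyphenyl N-isopropyl-N-(trimethylsilyl)carbamate F5. n-BuLi/TMEDA at −78 °C gives the aryllithium [6-[(tert-butyldimethylsilyl)oxy]-2-{[isopropyl(trimethylsilyl)carbamoyl]oxy}-3,4-dimethoxyphenyl]lithium F6. A TMSCl quench at −78 °C gives 3-[(tert-butyldimethylsilyl)oxy]-5,6-dimethoxy-2-(trimethylsilyl)phenyl N-isopropyl-N-(trimethylsilyl)carbamate F7, and aqueous work-up gives 3-[(tert-butyldimethylsilyl)oxy]-5,6-dimethoxy-2-(trimethylsilyl)phenyl N-isopropylcarbamate F8. TBAF buffered with AcOH at 0 °C should then remove only the O-silyl group to give 8.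

Step 5. Two processes could spoil it:
- The silylphenoxide freed next to the tosylate may undergo a C-to-O silyl shift with loss of the sulfonate (premature aryne formation).
- The amine may attack the tosylate during the hours at 40 °C.

The fallback reverses the order of the two sulfonylations, so the triflate is installed while the other oxygen is a benzyl ether and the tosylate is added last under brief, cold conditions. It sets out from 8 and comes back at 11. BnBr/K2CO3 in acetone gives 3-(benzyloxy)-5,6-dimethoxy-2-(trimethylsilyl)phenyl N-isopropylcarbamate F9. DBU/Et2NH gives 3-(benzyloxy)-5,6-dimethoxy-2-(trimethylsilyl)phenol F10, and PhNTf2 gives 3-(benzyloxy)-5,6-dimethoxy-2-(trimethylsilyl)phenyl trifluoromethanesulfonate F11. Neutral hydrogenolysis (H2, 10% Pd/C, EtOAc) gives 3-hydroxy-5,6-dimethoxy-2-(trimethylsilyl)phenyl trifluoromethanesulfonate F12. TsCl/Et3N/DMAP at 0 °C, the known way of sulfonylating 3-hydroxy-2-silylaryl triflates, should then give 11.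

**Further compounds**
F1 | step 10 | 2-iodo-3-[(isopropylcarbamoyl)oxy]-4,5-dimethoxyphenyl 4-methylbenzenesulfonate | COc1cc(OS(=O)(=O)c2ccc(C)cc2)c(I)c(OC(=O)NC(C)C)c1OC
F2 | step 10 | 3-hydroxy-2-iodo-4,5-dimethoxyphenyl 4-methylbenzenesulfonate | COc1cc(OS(=O)(=O)c2ccc(C)cc2)c(I)c(O)c1OC
F3 | step 10 | 1-(benzyloxy)-4-ethynyl-2,3-dimethoxybenzene | C#Cc1ccc(OCc2ccccc2)c(OC)c1OC
F4 | step 3 | 5-[(tert-butyldimethylsilyl)oxy]-2,3-dimethoxyphenyl N-isopropylcarbamate | COc1cc(O[Si](C)(C)C(C)(C)C)cc(OC(=O)NC(C)C)c1OC
F5 | step 3 | 5-[(tert-butyldimethylsilyl)oxy]-2,3-dimethoxyphenyl N-isopropyl-N-(trimethylsilyl)carbamate | COc1cc(O[Si](C)(C)C(C)(C)C)cc(OC(=O)N(C(C)C)[Si](C)(C)C)c1OC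
F6 | step 3 | [6-[(tert-butyldimethylsilyl)oxy]-2-{[isopropyl(trimethylsilyl)carbamoyl]oxy}-3,4-dimethoxyphenyl]lithium | COc1cc(O[Si](C)(C)C(C)(C)C)c([Li])c(OC(=O)N(C(C)C)[Si](C)(C)C)c1OC
F7 | step 3 | 3-[(tert-butyldimethylsilyl)oxy]-5,6-dimethoxy-2-(trimethylsilyl)phenyl N-isopropyl-N-(trimethylsilyl)carbamate | COc1cc(O[Si](C)(C)C(C)(C)C)c([Si](C)(C)C)c(OC(=O)N(C(C)C)[Si](C)(C)C)c1OC
F8 | step 3 | 3-[(tert-butyldimethylsilyl)oxy]-5,6-dimethoxy-2-(trimethylsilyl)phenyl N-isopropylcarbamate | COc1cc(O[Si](C)(C)C(C)(C)C)c([Si](C)(C)C)c(OC(=O)NC(C)C)c1OC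
F9 | step 5 | 3-(benzyloxy)-5,6-dimethoxy-2-(trimethylsilyl)phenyl N-isopropylcarbamate | COc1cc(OCc2ccccc2)c([Si](C)(C)C)c(OC(=O)NC(C)C)c1OC
F10 | step 5 | 3-(benzyloxy)-5,6-dimethoxy-2-(trimethylsilyl)phenol | COc1cc(OCc2ccccc2)c([Si](C)(C)C)c(O)c1OC
F11 | step 5 | 3-(benzyloxy)-5,6-dimethoxy-2-(trimethylsilyl)phenyl trifluoromethanesulfonate | COc1cc(OCc2ccccc2)c([Si](C)(C)C)c(OS(=O)(=O)C(F)(F)F)c1OC
F12 | step 5 | 3-hydroxy-5,6-dimethoxy-2-(trimethylsilyl)phenyl trifluoromethanesulfonate | COc1cc(O)c([Si](C)(C)C)c(OS(=O)(=O)C(F)(F)F)c1OC
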